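**Strategy.** Ring A (C1–C5, C10) is a cyclohexane fused to ring B through C5–C10, with its functionality (quaternary C4, cis-2,3-diol) on the C2–C5 flank. This lets both rings be cut back to one chain: an intramolecular Diels–Alder reaction of a trienone in which the (E)-diene C2=C3–C4(CO2Me)=C5 is tied through C6–C7–C8(=O)–C9 to the isopropenyl dienophile C10=C1. In one operation it forms C1–C2 and C5–C10, closes rings A and B as a trans-decalin, and sets C5 and C10 from the single C9 stereocentre. The surviving C3=C4 enoate then delivers C4 (deconjugative methylation) and the diol; the C8 ketone delivers the C7=C8 methyl alkene.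

Key step: step 9

Remark on conventions and assumptions: labdane locants (C1–C20) are used for all intermediates in the explanations. α/β refer to the drawing with ring A on the left and C10 at the top, in which the target carries the C20 methyl, the C19 acetoxymethyl group and the C9 side chain on the lower (α) face, and H-5, H-9, C18 and both hydroxyls on the upper (β) face; the target is (2S,3R,4R,5S,9R,10S,13R). (R)-Citronellal, pent-4-yn-1-ol, B2pin2, vinyl bromide and both antipodes of the TRIP phosphoric acid are taken as purchased.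

**Step 1**
Reactants: 1 (R)-citronellal
Product: 2 (6R)-8,8-dimethoxy-2,6-dimethyloct-2-ene
Conditions: HC(OMe)3, MeOH, PPTS (cat.), 0 °C to rt
Reagents that add atoms: trimethyl orthoformate, COC(OC)OC
Why: Acid-catalysed acetalisation with a mild catalyst (to avoid the ene cyclisation of citronellal) masks C15 at the aldehyde level for all later base, hydride and organometallic steps and leaves C13 (R, from the chiral pool) untouched.

**Step 2**
Reactants: 2 (6R)-8,8-dimethoxy-2,6-dimethyloct-2-ene
Product: 3 (2E,6R)-8,8-dimethoxy-2,6-dimethyloct-2-en-1-ol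
Conditions: SeO2 (0.3 equiv), t-BuOOH (anhydrous, decane), CH2Cl2, 0 °C to rt
Reagents that add atoms: tert-butyl hydroperoxide, CC(C)(C)OO (terminal oxidant; oxygen is passed on through SeO2, O=[Se]=O)
Why: Catalytic SeO2 allylic oxidation (ene reaction, then [2,3]-shift) should hydroxylate the (E)-methyl of the trisubstituted alkene selectively and give the E allylic alcohol.

**Step 3**
Reactants: 3 (2E,6R)-8,8-dimethoxy-2,6-dimethyloct-2-en-1-ol
Product: 4 2-[(2E,6R)-8,8-dimethoxy-2,6-dimethyloct-2-en-1-yl]-4,4,5,5-tetramethyl-1,3,2-dioxaborolane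
Conditions: B2pin2, [Pd(MeCN)4](BF4)2 (5 mol%), DMSO/MeOH, rt
Reagents that add atoms: bis(pinacolato)diboron, CC1(C)OB(OC1(C)C)B1OC(C)(C)C(C)(C)O1
Why: Palladium-catalysed borylation of a free allylic alcohol proceeds through an allylpalladium intermediate that is borylated at its unsubstituted terminus, and the syn allyl complex should keep the E geometry on which step 7 depends.

**Step 4**
Reactants: 5 pent-4-yn-1-ol
Product: 6 methyl 6-hydroxyhex-2-ynoate
Conditions: n-BuLi (2.1 equiv), THF, −78 °C; ClCO2Me (1.0 equiv), −78 °C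
Reagents that add atoms: methyl chloroformate, COC(=O)Cl
Why: Acylation of a lithium acetylide with a chloroformate; in the O,C-dilithio species the acetylide carbon is the more reactive site, so the alkynoate should form with the hydroxyl left free.

**Step 5**
Reactants: 6 methyl 6-hydroxyhex-2-ynoate
Product: 8 methyl (2Z)-2-ethenyl-6-hydroxyhex-2-enoate, via alkenylstannane 7 (not isolated)
Conditions: Bu3SnH, Pd(PPh3)4 (3 mol%), THF, 0 °C to rt; then vinyl bromide, CuI, DMF, 50 °C
Reagents that add atoms: vinyl bromide, C=CBr; tributyltin hydride, CCCC[SnH](CCCC)CCCC (tin only in intermediate 7)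
Why: Palladium-catalysed syn-hydrostannation of the alkynoate (tin α to the ester, H cis to tin) followed by Stille coupling with retention fixes the diene geometry, the C6 chain ending cis to the ester and trans to the vinyl group.

**Step 6**
Reactants: 8 methyl (2Z)-2-ethenyl-6-hydroxyhex-2-enoate
Product: 9 methyl (2Z)-2-ethenyl-6-oxohex-2-enoate
Conditions: Dess–Martin periodinane, NaHCO3, CH2Cl2, 0 °C
Reagents that add atoms: none
Why: Buffered Dess–Martin oxidation of the primary alcohol gives the aldehyde under neutral conditions that spare the electron-poor diene; the aldehyde would be used at once.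

**Step 7**
Reactants: 9 methyl (2Z)-2-ethenyl-6-oxohex-2-enoate; 4 the (E)-allylboronate
Product: 10 methyl (2Z,6R,7S)-7-[(3R)-5,5-dimethoxy-3-methylpentyl]-2-ethenyl-6-hydroxy-8-methylnona-2,8-dienoate
Conditions: (S)-TRIP phosphoric acid (5 mol%), 4 Å MS, toluene, −30 °C
Reagents that add atoms: none
Why: Chiral phosphoric acid-catalysed allylboration through a closed chair transition state: the E boronate gives the anti adduct, and the catalyst antipode expected to direct attack to the Si face of the aldehyde sets C9 (the target's C9) together with a transient C8 carbinol, while bond formation at the γ-carbon creates the isopropenyl dienophile.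

**Step 8**
Reactants: 10 the anti homoallylic alcohol
Product: 11 methyl (2Z,7S)-7-[(3R)-5,5-dimethoxy-3-methylpentyl]-2-ethenyl-8-methyl-6-oxonona-2,8-dienoate
Conditions: Dess–Martin periodinane, NaHCO3, CH2Cl2, 0 °C
Reagents that add atoms: none
Why: Buffered Dess–Martin oxidation should give the β,γ-unsaturated ketone without conjugation or epimerisation at C9; the ketone removes a hydroxyl that could add to the dienoate and is the later handle for the C7=C8 alkene.

**Step 9**
Reactants: 11 the trienone
Product: 12 methyl 15,15-dimethoxy-8-oxo-17,18-dinorlabd-3-en-19-oate (trans-decalin; 5β-H, 9β-H, 10α-CH3, 9α side chain, 13R)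
Conditions: toluene (0.005 M), BHT (cat.), 150 °C, sealed tube (base-washed glass)
Reagents that add atoms: none
Why: On heating, the s-cis (E)-diene C2=C3–C4(CO2Me)=C5 and the tethered 1,1-disubstituted alkene C10=C1 undergo a concerted, asynchronous thermal [4+2] cycloaddition that forms C1–C2 and C5–C10 together and leaves the C3=C4 enoate. The closest known reaction type is the type 1 intramolecular Diels–Alder reaction of 1,7,9-decatrienes to trans-octalins. Ring B closes through the four-atom tether C6–C7–C8(=O)–C9 as a chair-like six-membered ring across the new C5–C10 bond, and ring A closes as the cyclohexene of the cycloaddition (fused mode, enforced by the tether length). C5 and C10 are the new stereocentres: their trans relationship follows from the transition state with the C10 methyl endo and the tether exo, because the endo-tether alternative would push C8, C9 and the side chain under the C4 ester, and their absolute sense is relayed from C9, whose side chain sits equatorial on the chair-like tether, anti to the forming C5–C10 bond, with C9–H eclipsing the isopropenyl plane. The step needs trans fusion, one diene face relative to C9 and no epimerisation at C9 before ring closure; the fixed E diene geometry, the equatorial preference of the C9 chain next to the sp2 C8 and the neutral, radical-inhibited conditions are relied on for these. After cyclisation the equatorial C9 chain α to the C8 ketone is also the thermodynamic one, so late epimerisation cannot erode it.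

**Step 10**
Reactants: 12 the cycloadduct
Product: 13 methyl 15,15-dimethoxy-8-(trifluoromethylsulfonyloxy)-17,18-dinorlabda-3,7-dien-19-oate
Conditions: KN(SiMe3)2, THF, −78 °C; PhNTf2, −78 to 0 °C
Reagents that add atoms: N-phenylbis(trifluoromethanesulfonimide), O=S(=O)(N(c1ccccc1)S(=O)(=O)C(F)(F)F)C(F)(F)F
Why: Kinetic enolisation of the C8 ketone at the unhindered C7 methylene (C9 is tertiary and next to the quaternary C10) and O-sulfonylation give the C7=C8 enol triflate, which masks the future alkene in an electron-poor form inert to base, hydride and osmylation.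

**Step 11**
Reactants: 13 the enol triflate
Product: 14 methyl 15,15-dimethoxy-8-(trifluoromethylsulfonyloxy)-17-norlabda-2,7-dien-19-oate (4β-CH3, 4α-CO2Me)
Conditions: LiN(i-Pr)2, THF/HMPA, −78 °C; MeI, −78 to −40 °C
Reagents that add atoms: iodomethane, CI
Why: Deconjugative α-alkylation of an α,β-unsaturated ester: γ-deprotonation at C2 gives the extended enolate, which is methylated at C4 from the β face, anti to the axial C10 methyl, so that C18 becomes equatorial, the C19 ester axial, and the double bond moves to C2=C3.

**Step 12**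
Reactants: 14 the quaternary ester
Product: 15 15,15-dimethoxy-8-(trifluoromethylsulfonyloxy)-17-norlabda-2,7-dien-19-ol
Conditions: i-Bu2AlH (3 equiv), CH2Cl2, −78 to 0 °C; Rochelle salt work-up
Reagents that add atoms: none
Why: Hydride reduction of the hindered neopentyl ester gives the C19 primary alcohol, with acetal, enol triflate and alkene inert.

**Step 13**
Reactants: 15 the C19 alcohol
Product: 16 19-acetoxy-15,15-dimethoxy-17-norlabda-2,7-dien-8-yl trifluoromethanesulfonate
Conditions: Ac2O, pyridine, DMAP (cat.), CH2Cl2, rt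
Reagents that add atoms: acetic anhydride, CC(=O)OC(C)=O
Why: Acylation of the only hydroxyl group installs the C19 acetate before the diol exists, so no selectivity among hydroxyls is needed.

**Step 14**
Reactants: 16 the acetate
Product: 17 19-acetoxy-2β,3β-dihydroxy-15,15-dimethoxy-17-norlabd-7-en-8-yl trifluoromethanesulfonate
Conditions: OsO4 (2 mol%), NMO, acetone/H2O, rt
Reagents that add atoms: osmium tetroxide, O=[Os](=O)(=O)=O (catalytic oxygen carrier); N-methylmorpholine N-oxide, C[N+]1([O-])CCOCC1; water, O
Why: Upjohn syn-dihydroxylation of the only electron-rich alkene (the enol triflate should not react) from the β face of C2=C3, opposite the axial C10 methyl and the axial C4 acetoxymethyl group, sets C2 and C3 as the cis 2β,3β-diol.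

**Step 15**
Reactants: 17 the diol triflate
Product: 19 aldehyde 19-acetoxy-2β,3β-dihydroxylabd-7-en-15-al, via dimethyl acetal 18 (not isolated)
Conditions: MeZnCl (6 equiv), Pd(PPh3)4 (5 mol%), THF, 50 °C; then 1 M HCl, THF, rt
Reagents that add atoms: methylzinc chloride, C[Zn]Cl; water, O
Why: Negishi coupling of the enol triflate at zerovalent palladium installs the C17 methyl with the double bond fixed at C7=C8 (the organozinc tolerates the acetate and is only consumed by the free hydroxyls), and the acidic work-up hydrolyses the dimethyl acetal to the C15 aldehyde.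

**Step 16**
Reactants: 19 the C15 aldehyde
Product: 20 (2S,3R,4R,5S,9R,10S,13R)-19-acetoxy-2,3-dihydroxylabd-7-en-15-oic acid (target)
Conditions: NaClO2, NaH2PO4, 2-methyl-2-butene, t-BuOH/H2O, rt
Reagents that add atoms: sodium chlorite, [Na+].[O-]Cl=O
Why: Pinnick oxidation converts the aldehyde into the carboxylic acid without touching the diol, the acetate or the trisubstituted alkene, the hypochlorite being scavenged by 2-methyl-2-butene.

**Compound list**

1 | (R)-citronellal, (3R)-3,7-dimethyloct-6-enal | CC(C)=CCC[C@@H](C)CC=O | starting material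
2 | (6R)-8,8-dimethoxy-2,6-dimethyloct-2-ene | CC(C)=CCC[C@@H](C)CC(OC)OC | intermediate
3 | (2E,6R)-8,8-dimethoxy-2,6-dimethyloct-2-en-1-ol | OC/C(C)=C/CC[C@@H](C)CC(OC)OC | intermediate
4 | 2-[(2E,6R)-8,8-dimethoxy-2,6-dimethyloct-2-en-1-yl]-4,4,5,5-tetramethyl-1,3,2-dioxaborolane | CC1(C)OB(C/C(C)=C/CC[C@@H](C)CC(OC)OC)OC1(C)C | intermediate
5 | pent-4-yn-1-ol | C#CCCCO | starting material
6 | methyl 6-hydroxyhex-2-ynoate | COC(=O)C#CCCCO | intermediate
7 | methyl (2E)-6-hydroxy-2-(tributylstannyl)hex-2-enoate | CCCC[Sn](CCCC)(CCCC)/C(C(=O)OC)=C/CCCO | intermediate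
8 | methyl (2Z)-2-ethenyl-6-hydroxyhex-2-enoate | C=C/C(C(=O)OC)=C/CCCO | intermediate
9 | methyl (2Z)-2-ethenyl-6-oxohex-2-enoate | C=C/C(C(=O)OC)=C/CCC=O | intermediate
10 | methyl (2Z,6R,7S)-7-[(3R)-5,5-dimethoxy-3-methylpentyl]-2-ethenyl-6-hydroxy-8-methylnona-2,8-dienoate | C=C/C(C(=O)OC)=C/CC[C@@H](O)[C@@H](CC[C@@H](C)CC(OC)OC)C(C)=C | intermediate
11 | methyl (2Z,7S)-7-[(3R)-5,5-dimethoxy-3-methylpentyl]-2-ethenyl-8-methyl-6-oxonona-2,8-dienoate | C=C/C(C(=O)OC)=C/CCC(=O)[C@@H](CC[C@@H](C)CC(OC)OC)C(C)=C | intermediate
12 | methyl 15,15-dimethoxy-8-oxo-17,18-dinorlabd-3-en-19-oate (5β-H, 9β-H, 10α-CH3, 13R) | COC(=O)C=1[C@H]2CCC(=O)[C@@H](CC[C@@H](C)CC(OC)OC)[C@]2(C)CCC=1 | intermediate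
13 | methyl 15,15-dimethoxy-8-(trifluoromethylsulfonyloxy)-17,18-dinorlabda-3,7-dien-19-oate | COC(=O)C=1[C@H]2CC=C(OS(=O)(=O)C(F)(F)F)[C@@H](CC[C@@H](C)CC(OC)OC)[C@]2(C)CCC=1 | intermediate
14 | methyl 15,15-dimethoxy-8-(trifluoromethylsulfonyloxy)-17-norlabda-2,7-dien-19-oate (4β-CH3, 4α-CO2Me) | COC(=O)[C@@]1(C)[C@H]2CC=C(OS(=O)(=O)C(F)(F)F)[C@@H](CC[C@@H](C)CC(OC)OC)[C@]2(C)CC=C1 | intermediate
15 | 15,15-dimethoxy-8-(trifluoromethylsulfonyloxy)-17-norlabda-2,7-dien-19-ol | OC[C@@]1(C)[C@H]2CC=C(OS(=O)(=O)C(F)(F)F)[C@@H](CC[C@@H](C)CC(OC)OC)[C@]2(C)CC=C1 | intermediate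
16 | 19-acetoxy-15,15-dimethoxy-17-norlabda-2,7-dien-8-yl trifluoromethanesulfonate | CC(=O)OC[C@@]1(C)[C@H]2CC=C(OS(=O)(=O)C(F)(F)F)[C@@H](CC[C@@H](C)CC(OC)OC)[C@]2(C)CC=C1 | intermediate
17 | 19-acetoxy-2β,3β-dihydroxy-15,15-dimethoxy-17-norlabd-7-en-8-yl trifluoromethanesulfonate | CC(=O)OC[C@@]1(C)[C@H]2CC=C(OS(=O)(=O)C(F)(F)F)[C@@H](CC[C@@H](C)CC(OC)OC)[C@]2(C)C[C@H](O)[C@@H]1O | intermediate
18 | 19-acetoxy-15,15-dimethoxylabd-7-ene-2β,3β-diol | CC(=O)OC[C@@]1(C)[C@H]2CC=C(C)[C@@H](CC[C@@H](C)CC(OC)OC)[C@]2(C)C[C@H](O)[C@@H]1O | intermediate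
19 | 19-acetoxy-2β,3β-dihydroxylabd-7-en-15-al | CC(=O)OC[C@@]1(C)[C@H]2CC=C(C)[C@@H](CC[C@@H](C)CC=O)[C@]2(C)C[C@H](O)[C@@H]1O | intermediate
20 | (2S,3R,4R,5S,9R,10S,13R)-19-acetoxy-2,3-dihydroxylabd-7-en-15-oic acid | CC(=O)OC[C@@]1(C)[C@H]2CC=C(C)[C@@H](CC[C@@H](C)CC(=O)O)[C@]2(C)C[C@H](O)[C@@H]1O | target

**Step count and risks**

Total steps: 16. Longest linear sequence: 13 (steps 1–3 or 4–6, then 7–16).

Steps most likely to fail:

1. Step 9 (intramolecular Diels–Alder). The C9 centre, α to the ketone and allylic, could epimerise by enolisation before ring closure. Face selectivity relative to C9 or the exo-tether preference could be insufficient, and the electron-poor diene could oligomerise or enter ene pathways at the temperature needed. Fallback: setting out from 10, Mitsunobu inversion at C8 (4-nitrobenzoic acid, PPh3, DIAD) would give the inverted 4-nitrobenzoate F1. In F1 the C8 oxygen and the C9 chain can both be equatorial on the chair-like tether, and C9 is no longer next to a carbonyl. Thermal cyclisation of F1 would give the decalin ester F2, methanolysis (K2CO3, MeOH) the 8β-alcohol F3, and Dess–Martin oxidation would come back to the route at 12.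

2. Step 7 (catalytic asymmetric allylboration). Enantio- and diastereocontrol could be poor with a functionalised aliphatic aldehyde and a β-methyl, γ-alkyl boronate; the acid catalyst could be inhibited by the acetal or ester; any Z boronate would leak into the wrong C9 epimer. Fallback: setting out from 3, Appel bromination (CBr4, PPh3) would give the allylic bromide F4. Nozaki–Hiyama–Kishi allylation of 9 with F4 (CrCl2, Et3N, chiral sulfonamide-oxazoline ligand, THF) passes through a γ-selective chair transition state that gives the anti adduct from either bromide geometry, and would come back at 10.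

3. Step 3 (borylation of the allylic alcohol). The E geometry could be lost by syn/anti isomerisation of the 2-methyl-substituted allylpalladium intermediate, or the boronate could be protodeborylated in the protic medium. Fallback: setting out from 2, ozonolysis (O3, then PPh3) would give the aldehyde F5. A Stork–Zhao-type Wittig reaction with Ph3P=C(CH3)I would give the (Z)-2-iodoalkene F6, and iodine–lithium exchange (t-BuLi) followed by homologation with ClCH2Bpin would give the geometrically defined (Z)-allylboronate F7. Allylboration of 9 with F7 under the (R)-TRIP acid (Re-face attack) would give the syn alcohol F8, which has the same C9 configuration as 10, and Dess–Martin oxidation would come back at 11.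

**Further compounds**

F1 | step 9 | methyl (2Z,6S,7S)-7-[(3R)-5,5-dimethoxy-3-methylpentyl]-2-ethenyl-8-methyl-6-(4-nitrobenzoyloxy)nona-2,8-dienoate | C=C/C(C(=O)OC)=C/CC[C@H](OC(=O)c1ccc(cc1)[N+](=O)[O-])[C@@H](CC[C@@H](C)CC(OC)OC)C(C)=C
F2 | step 9 | methyl 15,15-dimethoxy-8β-(4-nitrobenzoyloxy)-17,18-dinorlabd-3-en-19-oate | COC(=O)C=1[C@H]2CC[C@H](OC(=O)c3ccc(cc3)[N+](=O)[O-])[C@@H](CC[C@@H](C)CC(OC)OC)[C@]2(C)CCC=1
F3 | step 9 | methyl 8β-hydroxy-15,15-dimethoxy-17,18-dinorlabd-3-en-19-oate | COC(=O)C=1[C@H]2CC[C@H](O)[C@@H](CC[C@@H](C)CC(OC)OC)[C@]2(C)CCC=1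
F4 | step 7 | (2E,6R)-1-bromo-8,8-dimethoxy-2,6-dimethyloct-2-ene | BrC/C(C)=C/CC[C@@H](C)CC(OC)OC
F5 | step 3 | (4R)-6,6-dimethoxy-4-methylhexanal | O=CCC[C@@H](C)CC(OC)OC
F6 | step 3 | (2Z,6R)-2-iodo-8,8-dimethoxy-6-methyloct-2-ene | C/C(I)=C/CC[C@@H](C)CC(OC)OC
F7 | step 3 | 2-[(2Z,6R)-8,8-dimethoxy-2,6-dimethyloct-2-en-1-yl]-4,4,5,5-tetramethyl-1,3,2-dioxaborolane | CC1(C)OB(C/C(C)=C\CC[C@@H](C)CC(OC)OC)OC1(C)C
F8 | step 3 | methyl (2Z,6S,7S)-7-[(3R)-5,5-dimethoxy-3-methylpentyl]-2-ethenyl-6-hydroxy-8-methylnona-2,8-dienoate | C=C/C(C(=O)OC)=C/CC[C@H](O)[C@@H](CC[C@@H](C)CC(OC)OC)C(C)=C
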